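**Opening charge.** You charge 20 mM substrate and 21.0 mM coupling partner. At one of each per product, substrate is the limiting reagent of this flask.

| flask | substrate | coupling partner | remark | time |
|---|---|---|---|---|
| spring | 20 mM | 14 mM | run made earlier |  |
| midnight | 20 mM | 32 mM | run made earlier |  |
| flask | 20 mM | 21.0 mM |  | 25 min |

| run | time / min | product / % |
|---|---|---|
| spring | 4.00 | 8 |
| spring | 6.00 | 10 |
| spring | 10.0 | 10 |
| spring | 15.0 | 12 |
| midnight | 4.00 | 17 |
| midnight | 6.00 | 21 |
| midnight | 10.0 | 22 |
| midnight | 15.0 | 21 |

(readings scatter by 1.5 percentage points)



1. the best time, 25 min at the latest, for product
2. the amount of product, in percent of the substrate charged, at that time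
3. earliest time at which at least nineteen twentieths of that best amount are there, in min
4. latest time at which they still are, in min

**Plateau ratio.** Both earlier runs hold the same substrate charge. From 6.00 min on, their readings stay within one standard deviation of their means, 10.7% in the spring run and 21.3% in the midnight run, so neither run dates a peak. Pooled, they give 0.139 as the plateau ratio, [product] at plateau over [coupling partner] charged.

**The ledger.** My entry for this flask is 2.92 mM product, which is 14.6% of the substrate charged. The same amount comes off the coupling partner and leaves 18.1 mM of it, so this entry does not exhaust the partner. The last line is 17.1 mM of substrate outside product, and no reading says where it stands.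

The forecast, a little above my entry at 15%, puts the best time at 25 min and the window from 7.5 min to 25 min, and it expects “a flat plateau through 25 min”.

**The flask.** This flask peaks at 15.7% after 14.1 min. The window asked for runs from 9.01 min to 21.9 min.

    substrate + coupling partner ⇌ product (K = 39.1 M⁻¹, k = 2.26 M⁻¹ min⁻¹)
    2 substrate → homo dimer (k = 5.04 M⁻¹ min⁻¹)

**Closed books.** In this flask, the homo dimer step uses substrate at 4.2 times the forward rate of the product step at the start, and at 0.79 times that rate at 25.0 min. At the best time this flask holds 61.8% homo dimer, counted in substrate, beside 22.5% substrate and 15.7% product. The plateau ratio gave 14.6% for this flask against 15.7%. For the neighbour flask with 84 mM coupling partner it gives 58.4%, where that flask's best is 46.3%.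

The earlier runs and the new flask were generated by integration for substances that don't exist, and the scatter is random.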